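**Strategy.** Everything rests on disconnecting the C5–C6 bond of the nonadecanoyl chain, a CH2–CH2 link four carbons beyond the ester carbonyl and far from the oxolane ring, the cyclononadiene ring and all four stereocentres. In one operation a copper-catalysed Csp3–Csp3 coupling joins tetradecylmagnesium chloride to the 5-bromopentanoate of the complete, unprotected core and gives the target directly. That precursor is built from (S)-linalool: Sharpless epoxidation fixes the quaternary oxolane carbon, SN2 opening by an isobutenyl copper reagent fixes its neighbour, an oxonium-ene cyclisation closes the oxolane, and ring-closing metathesis closes the Z-cyclononene.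

Key step: step 18

Assumption: (S)-(+)-linalool of high ee and diethyl (3-methylbut-2-en-1-yl)phosphonate are taken as purchasable; otherwise both are standard preparations (geraniol by Sharpless epoxidation and reductive epoxide opening; Arbuzov reaction of prenyl bromide with triethyl phosphite).

Abbreviations: TES = triethylsilyl, TBDPS = tert-butyldiphenylsilyl, PMB = 4-methoxybenzyl, MOM = methoxymethyl. Bicyclic compounds are numbered as 1H-cyclonona[c]furans (C1 quaternary, O2, C3, C3a, C4–C10, C10a).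

**Step 1**
Reactants: 1 (S)-(+)-linalool
Product: 2 (3S)-3,7-dimethyl-3-(triethylsilyloxy)octa-1,6-diene
Conditions: TESOTf, 2,6-lutidine, CH2Cl2, 0 °C
Reagents that add atoms: triethylsilyl trifluoromethanesulfonate, CC[Si](CC)(CC)OS(=O)(=O)C(F)(F)F
Why: Silylation of the tertiary allylic alcohol with a silyl triflate and a hindered base is routine, leaves the (S) centre untouched and blocks oxa-Michael and epoxide-opening side reactions of this hydroxyl in steps 3–7.

**Step 2**
Reactants: 2 (3S)-3,7-dimethyl-3-(triethylsilyloxy)octa-1,6-diene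
Product: 4 (4S)-4-methyl-4-(triethylsilyloxy)hex-5-enal, via ozonide 3 (not isolated)
Conditions: O3 (1 equiv, Sudan Red 7B end point), CH2Cl2, −78 °C; then Me2S, −78 °C → rt
Reagents that add atoms: ozone, [O-][O+]=O
Why: Chemoselective ozonolysis: the electron-rich trisubstituted olefin should react far faster than the hindered monosubstituted vinyl group, and reductive work-up of ozonide 3 should give the aldehyde.

**Step 3**
Reactants: 4 (4S)-4-methyl-4-(triethylsilyloxy)hex-5-enal; 5 ethyl 2-(diethoxyphosphoryl)acrylate; 6 4-methoxybenzyl alcohol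
Product: 8 ethyl (2E,6S)-2-[(4-methoxybenzyloxy)methyl]-6-methyl-6-(triethylsilyloxy)octa-2,7-dienoate, via sodium phosphonate carbanion 7 (not isolated)
Conditions: 6, NaH, THF, 0 °C; 5, −20 → 0 °C; then 4, 0 °C → rt
Reagents that add atoms: none
Why: Tandem oxa-Michael/Horner–Wadsworth–Emmons reaction: the PMB alkoxide adds to the phosphonoacrylate to give carbanion 7, which should olefinate 4 with the alkyl chain trans to the ester (usual E preference of α-substituted phosphonoacetates), any Z isomer being removed by chromatography.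

**Step 4**
Reactants: 8 ethyl (2E,6S)-2-[(4-methoxybenzyloxy)methyl]-6-methyl-6-(triethylsilyloxy)octa-2,7-dienoate
Product: 9 (2Z,6S)-2-[(4-methoxybenzyloxy)methyl]-6-methyl-6-(triethylsilyloxy)octa-2,7-dien-1-ol
Conditions: DIBAL-H, CH2Cl2, −78 °C; Rochelle salt
Reagents that add atoms: none
Why: DIBAL-H 1,2-reduction of an enoate to the allylic alcohol at low temperature should leave the silyl and PMB ethers and both olefins untouched.

**Step 5**
Reactants: 9 (2Z,6S)-2-[(4-methoxybenzyloxy)methyl]-6-methyl-6-(triethylsilyloxy)octa-2,7-dien-1-ol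
Product: 10 [(2R,3S)-2-[(4-methoxybenzyloxy)methyl]-3-[(3S)-3-methyl-3-(triethylsilyloxy)pent-4-enyl]oxiran-2-yl]methanol
Conditions: Ti(OiPr)4 (cat.), L-(+)-diethyl tartrate (cat.), t-BuOOH, 4 Å MS, CH2Cl2, −20 °C
Reagents that add atoms: tert-butyl hydroperoxide, CC(C)(C)OO
Why: Sharpless asymmetric epoxidation: the L-(+)-tartrate catalyst should deliver oxygen to the face of the trisubstituted allylic alcohol that gives the (2R,3S)-epoxide, so reagent control sets the future quaternary oxolane carbon and (before inversion) its neighbour, while the non-allylic vinyl group is inert.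

**Step 6**
Reactants: 10 [(2R,3S)-2-[(4-methoxybenzyloxy)methyl]-3-[(3S)-3-methyl-3-(triethylsilyloxy)pent-4-enyl]oxiran-2-yl]methanol
Product: 11 tert-butyl{[(2S,3S)-2-[(4-methoxybenzyloxy)methyl]-3-[(3S)-3-methyl-3-(triethylsilyloxy)pent-4-enyl]oxiran-2-yl]methoxy}diphenylsilane
Conditions: TBDPSCl, imidazole, DMF, rt
Reagents that add atoms: tert-butyl(chloro)diphenylsilane, CC(C)(C)[Si](Cl)(c1ccccc1)c1ccccc1
Why: Silylation of the primary hydroxyl prevents alkoxide-driven pathways in step 7 and marks this CH2O as the later ester site, distinct from the PMB-protected CH2O that becomes the dienyl group.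

**Step 7**
Reactants: 11 tert-butyl{[(2S,3S)-2-[(4-methoxybenzyloxy)methyl]-3-[(3S)-3-methyl-3-(triethylsilyloxy)pent-4-enyl]oxiran-2-yl]methoxy}diphenylsilane; 12 2-methylprop-1-enylmagnesium bromide
Product: 13 (2S,3S,6S)-1-(tert-butyldiphenylsilyloxy)-2-[(4-methoxybenzyloxy)methyl]-6-methyl-3-(2-methylprop-1-enyl)-6-(triethylsilyloxy)oct-7-en-2-ol
Conditions: 12, CuI (20 mol%), THF, −30 → 0 °C
Reagents that add atoms: none
Why: Copper-catalysed Grignard opening of a trisubstituted epoxide should occur by SN2 attack at the less substituted carbon (not the fully substituted carbon carrying two CH2O groups) with inversion, which sets the stereocentre that becomes C-10a and unveils the tertiary alcohol.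

**Step 8**
Reactants: 13 (2S,3S,6S)-1-(tert-butyldiphenylsilyloxy)-2-[(4-methoxybenzyloxy)methyl]-6-methyl-3-(2-methylprop-1-enyl)-6-(triethylsilyloxy)oct-7-en-2-ol
Product: 14 methoxymethyl ether of 13 at the tertiary hydroxyl
Conditions: MOMCl, i-Pr2NEt, Bu4NI (cat.), ClCH2CH2Cl, 60 °C
Reagents that add atoms: chloromethyl methyl ether, COCCl
Why: MOM ether formation: O-alkylation of the hindered tertiary alcohol with the small, reactive chloromethyl ether installs the future C-3 of the oxolane as a latent oxocarbenium ion.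

**Step 9**
Reactants: 14 methoxymethyl ether of 13
Product: 16 (2S,3S,4R)-2-[(tert-butyldiphenylsilyloxy)methyl]-2-[(4-methoxybenzyloxy)methyl]-3-[(3S)-3-methyl-3-(triethylsilyloxy)pent-4-enyl]-4-(prop-1-en-2-yl)oxolane, via oxocarbenium triflate 15 (not isolated)
Conditions: TMSOTf, 2,6-di-tert-butyl-4-methylpyridine, CH2Cl2, −78 → −40 °C
Reagents that add atoms: none
Why: (3,5)-Oxonium-ene (Prins-type) cyclisation: TMSOTf ionises the MOM ether at its unhindered methoxy oxygen to 15, which should add to the proximal carbon of the trisubstituted olefin with transfer of a methyl hydrogen to give the 3-isopropenyl oxolane, A(1,3) strain with the cis-methyl group holding the allylic C–H in the olefin plane so that the tethered electrophile places the isopropenyl group trans to the neighbouring side chain (new centre C-4, R).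

**Step 10**
Reactants: 16 (2S,3S,4R)-4-(prop-1-en-2-yl)oxolane
Product: 17 (2S,3S,4R)-2-[(tert-butyldiphenylsilyloxy)methyl]-4-(3-chloroprop-1-en-2-yl)-2-[(4-methoxybenzyloxy)methyl]-3-[(3S)-3-methyl-3-(triethylsilyloxy)pent-4-enyl]oxolane
Conditions: Ca(OCl)2, CO2 (s), CH2Cl2–H2O, 0 °C
Reagents that add atoms: calcium hypochlorite, [Ca+2].[O-]Cl.[O-]Cl
Why: Ene-type allylic chlorination by HOCl should be selective for the electron-rich 1,1-disubstituted isopropenyl group, the only olefin with allylic hydrogens, and gives the 2-(chloromethyl)allyl unit with transposition of the double bond.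

**Step 11**
Reactants: 17 (2S,3S,4R)-4-(3-chloroprop-1-en-2-yl)oxolane; 18 vinylmagnesium bromide
Product: 19 (2S,3S,4R)-2-[(tert-butyldiphenylsilyloxy)methyl]-2-[(4-methoxybenzyloxy)methyl]-3-[(3S)-3-methyl-3-(triethylsilyloxy)pent-4-enyl]-4-(penta-1,4-dien-2-yl)oxolane
Conditions: 18, CuI (10 mol%), THF, −20 → 0 °C
Reagents that add atoms: none
Why: Copper-catalysed coupling of a vinyl Grignard reagent with an allylic chloride should give the skipped 1,4-diene, SN2 and SN2′ pathways leading to the same product because the allyl unit is symmetrical.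

**Step 12**
Reactants: 19 (2S,3S,4R)-4-(penta-1,4-dien-2-yl)oxolane
Product: 20 tert-butyl{[(1S,3aR,6Z,8S,10aS)-1-[(4-methoxybenzyloxy)methyl]-8-methyl-4-methylidene-8-(triethylsilyloxy)-3,3a,4,5,8,9,10,10a-octahydro-1H-cyclonona[c]furan-1-yl]methoxy}diphenylsilane
Conditions: Hoveyda–Grubbs II (10 mol%), 1,4-benzoquinone (20 mol%), toluene (1 mM), 80 °C
Reagents that add atoms: none
Why: Ring-closing metathesis: the catalyst should load on the unhindered allyl terminus (type I olefin), from which only closure onto the vinyl group of the silylated carbinol is possible, whereas the 1,1-disubstituted olefin and the hindered vinyl group (both type III) do not couple with each other; the trans-fused oxolane pre-organises the chains and the nine-membered ring enforces the Z olefin.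

**Step 13**
Reactants: 20 PMB/TBDPS/TES-protected bicycle
Product: 21 [(1S,3aR,6Z,8S,10aS)-1-[(tert-butyldiphenylsilyloxy)methyl]-8-methyl-4-methylidene-8-(triethylsilyloxy)-3,3a,4,5,8,9,10,10a-octahydro-1H-cyclonona[c]furan-1-yl]methanol
Conditions: DDQ, CH2Cl2–pH 7 buffer, 0 °C
Reagents that add atoms: none
Why: Oxidative PMB ether cleavage with DDQ under buffered conditions should leave the silyl ethers and the unconjugated olefins untouched.

**Step 14**
Reactants: 21 primary alcohol
Product: 22 (1R,3aR,6Z,8S,10aS)-1-[(tert-butyldiphenylsilyloxy)methyl]-8-methyl-4-methylidene-8-(triethylsilyloxy)-3,3a,4,5,8,9,10,10a-octahydro-1H-cyclonona[c]furan-1-carbaldehyde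
Conditions: Dess–Martin periodinane, NaHCO3, CH2Cl2, 0 °C → rt
Reagents that add atoms: none
Why: Dess–Martin oxidation of the neopentyl primary alcohol gives an aldehyde without α-hydrogen, which cannot enolise or epimerise.

**Step 15**
Reactants: 22 aldehyde; 23 diethyl (3-methylbut-2-en-1-yl)phosphonate
Product: 24 tert-butyl{[(1R,3aR,6Z,8S,10aS)-8-methyl-4-methylidene-1-[(1E)-4-methylpenta-1,3-dien-1-yl]-8-(triethylsilyloxy)-3,3a,4,5,8,9,10,10a-octahydro-1H-cyclonona[c]furan-1-yl]methoxy}diphenylsilane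
Conditions: 23, n-BuLi, THF–DMPU, −78 °C → rt
Reagents that add atoms: none
Why: Horner–Wadsworth–Emmons olefination with the lithiated allylic phosphonate (α-attack favoured because the γ-carbon carries two methyl groups) should give the E-disubstituted olefin of the 4-methylpenta-1,3-dienyl group.

**Step 16**
Reactants: 24 bis-silyl ether
Product: 25 (1R,3aR,6Z,8S,10aS)-1-(hydroxymethyl)-8-methyl-4-methylidene-1-[(1E)-4-methylpenta-1,3-dien-1-yl]-3,3a,4,5,8,9,10,10a-octahydro-1H-cyclonona[c]furan-8-ol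
Conditions: TBAF, THF, rt → 40 °C
Reagents that add atoms: none
Why: Fluoride-mediated desilylation should cleave both the primary TBDPS ether and the tertiary TES ether without touching the olefins.

**Step 17**
Reactants: 25 diol; 26 5-bromopentanoyl chloride
Product: 27 [(1R,3aR,6Z,8S,10aS)-8-hydroxy-8-methyl-4-methylidene-1-[(1E)-4-methylpenta-1,3-dien-1-yl]-3,3a,4,5,8,9,10,10a-octahydro-1H-cyclonona[c]furan-1-yl]methyl 5-bromopentanoate
Conditions: 26, pyridine, CH2Cl2, −20 → 0 °C
Reagents that add atoms: none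
Why: Acylation with the acid chloride should occur only at the primary hydroxyl, the tertiary allylic alcohol being inert under these conditions, and installs C1–C5 of the acyl chain with a primary bromide at C5.

**Step 18**
Reactants: 27 5-bromopentanoate; 28 tetradecylmagnesium chloride
Product: 30 [(1R,3aR,6Z,8S,10aS)-8-hydroxy-8-methyl-4-methylidene-1-[(1E)-4-methylpenta-1,3-dien-1-yl]-3,3a,4,5,8,9,10,10a-octahydro-1H-cyclonona[c]furan-1-yl]methyl nonadecanoate (CNP0120482.1), via chloromagnesium alkoxide 29 (not isolated)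
Conditions: 28 (2.5 equiv, slow addition), Li2CuCl4 (5 mol%), NMP (4 equiv), THF, −10 → 0 °C; aq NH4Cl
Reagents that add atoms: none
Why: The first equivalent of 28 converts the tertiary hydroxyl of 27 into the inert chloromagnesium alkoxide 29; Li2CuCl4 is reduced to copper(I), which forms a tetradecylcuprate that displaces the primary bromide at C5 by SN2-type oxidative addition and reductive elimination, forming the C5–C6 bond of the nonadecanoyl chain. The closest known reaction type is the Kochi–Tamura/Schlosser copper-catalysed coupling of alkyl Grignard reagents with primary alkyl bromides, which in its NMP-modified form is routinely run on ω-bromo esters. The step closes no ring and creates no stereocentre, so the four stereocentres, the Z ring olefin and the E diene are carried through unchanged. The selectivity needed is substitution at C–Br in preference to attack at the ester carbonyl or the π-systems: it should be secured by the fast copper-catalysed substitution at low temperature with slow Grignard addition, by the neopentyl position of the ester oxygen next to the quaternary C-1 of the oxolane, and by the absence of any allylic leaving group, isolated and conjugated olefins being unreactive towards alkylcopper and Grignard reagents. Aqueous NH4Cl then releases the tertiary alcohol of 30.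

**Compound list**

1 | (S)-(+)-linalool, (3S)-3,7-dimethylocta-1,6-dien-3-ol | C=C[C@@](C)(O)CCC=C(C)C | starting material
2 | (3S)-3,7-dimethyl-3-(triethylsilyloxy)octa-1,6-diene | C=C[C@@](C)(O[Si](CC)(CC)CC)CCC=C(C)C | intermediate
3 | 3,3-dimethyl-5-[(3S)-3-methyl-3-(triethylsilyloxy)pent-4-enyl]-1,2,4-trioxolane (ozonide) | C=C[C@@](C)(O[Si](CC)(CC)CC)CCC1OOC(C)(C)O1 | intermediate (not isolated)
4 | (4S)-4-methyl-4-(triethylsilyloxy)hex-5-enal | C=C[C@@](C)(O[Si](CC)(CC)CC)CCC=O | intermediate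
5 | ethyl 2-(diethoxyphosphoryl)acrylate | C=C(C(=O)OCC)P(=O)(OCC)OCC | starting material
6 | 4-methoxybenzyl alcohol | COc1ccc(CO)cc1 | starting material
7 | sodium salt of ethyl 2-(diethoxyphosphoryl)-3-(4-methoxybenzyloxy)propanoate | CCOC(=O)[C-](COCc1ccc(OC)cc1)P(=O)(OCC)OCC.[Na+] | intermediate (not isolated)
8 | ethyl (2E,6S)-2-[(4-methoxybenzyloxy)methyl]-6-methyl-6-(triethylsilyloxy)octa-2,7-dienoate | CCOC(=O)/C(COCc1ccc(OC)cc1)=C/CC[C@](C)(O[Si](CC)(CC)CC)C=C | intermediate
9 | (2Z,6S)-2-[(4-methoxybenzyloxy)methyl]-6-methyl-6-(triethylsilyloxy)octa-2,7-dien-1-ol | OC/C(COCc1ccc(OC)cc1)=C/CC[C@](C)(O[Si](CC)(CC)CC)C=C | intermediate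
10 | [(2R,3S)-2-[(4-methoxybenzyloxy)methyl]-3-[(3S)-3-methyl-3-(triethylsilyloxy)pent-4-enyl]oxiran-2-yl]methanol | OC[C@]1(COCc2ccc(OC)cc2)O[C@H]1CC[C@](C)(O[Si](CC)(CC)CC)C=C | intermediate
11 | tert-butyl{[(2S,3S)-2-[(4-methoxybenzyloxy)methyl]-3-[(3S)-3-methyl-3-(triethylsilyloxy)pent-4-enyl]oxiran-2-yl]methoxy}diphenylsilane | CC(C)(C)[Si](c1ccccc1)(c1ccccc1)OC[C@]1(COCc2ccc(OC)cc2)O[C@H]1CC[C@](C)(O[Si](CC)(CC)CC)C=C | intermediate
12 | 2-methylprop-1-enylmagnesium bromide | CC(C)=C[Mg]Br | starting material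
13 | (2S,3S,6S)-1-(tert-butyldiphenylsilyloxy)-2-[(4-methoxybenzyloxy)methyl]-6-methyl-3-(2-methylprop-1-enyl)-6-(triethylsilyloxy)oct-7-en-2-ol | CC(C)(C)[Si](c1ccccc1)(c1ccccc1)OC[C@@](O)(COCc2ccc(OC)cc2)[C@H](C=C(C)C)CC[C@](C)(O[Si](CC)(CC)CC)C=C | intermediate
14 | methoxymethyl ether of 13 (tertiary O–CH2–OMe) | CC(C)(C)[Si](c1ccccc1)(c1ccccc1)OC[C@@](OCOC)(COCc2ccc(OC)cc2)[C@H](C=C(C)C)CC[C@](C)(O[Si](CC)(CC)CC)C=C | intermediate
15 | O-methylidene oxocarbenium triflate derived from 14 | CC(C)(C)[Si](c1ccccc1)(c1ccccc1)OC[C@@]([O+]=C)(COCc2ccc(OC)cc2)[C@H](C=C(C)C)CC[C@](C)(O[Si](CC)(CC)CC)C=C.[O-]S(=O)(=O)C(F)(F)F | intermediate (not isolated)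
16 | (2S,3S,4R)-2-[(tert-butyldiphenylsilyloxy)methyl]-2-[(4-methoxybenzyloxy)methyl]-3-[(3S)-3-methyl-3-(triethylsilyloxy)pent-4-enyl]-4-(prop-1-en-2-yl)oxolane | CC(C)(C)[Si](c1ccccc1)(c1ccccc1)OC[C@]1(COCc2ccc(OC)cc2)OC[C@@H](C(C)=C)[C@@H]1CC[C@](C)(O[Si](CC)(CC)CC)C=C | intermediate
17 | (2S,3S,4R)-2-[(tert-butyldiphenylsilyloxy)methyl]-4-(3-chloroprop-1-en-2-yl)-2-[(4-methoxybenzyloxy)methyl]-3-[(3S)-3-methyl-3-(triethylsilyloxy)pent-4-enyl]oxolane | CC(C)(C)[Si](c1ccccc1)(c1ccccc1)OC[C@]1(COCc2ccc(OC)cc2)OC[C@@H](C(=C)CCl)[C@@H]1CC[C@](C)(O[Si](CC)(CC)CC)C=C | intermediate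
18 | vinylmagnesium bromide | C=C[Mg]Br | starting material
19 | (2S,3S,4R)-2-[(tert-butyldiphenylsilyloxy)methyl]-2-[(4-methoxybenzyloxy)methyl]-3-[(3S)-3-methyl-3-(triethylsilyloxy)pent-4-enyl]-4-(penta-1,4-dien-2-yl)oxolane | CC(C)(C)[Si](c1ccccc1)(c1ccccc1)OC[C@]1(COCc2ccc(OC)cc2)OC[C@@H](C(=C)CC=C)[C@@H]1CC[C@](C)(O[Si](CC)(CC)CC)C=C | intermediate
20 | tert-butyl{[(1S,3aR,6Z,8S,10aS)-1-[(4-methoxybenzyloxy)methyl]-8-methyl-4-methylidene-8-(triethylsilyloxy)-3,3a,4,5,8,9,10,10a-octahydro-1H-cyclonona[c]furan-1-yl]methoxy}diphenylsilane | C=C1C/C=C\[C@@](C)(O[Si](CC)(CC)CC)CC[C@H]2[C@H]1CO[C@@]2(COCc3ccc(OC)cc3)CO[Si](c3ccccc3)(c3ccccc3)C(C)(C)C | intermediate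
21 | [(1S,3aR,6Z,8S,10aS)-1-[(tert-butyldiphenylsilyloxy)methyl]-8-methyl-4-methylidene-8-(triethylsilyloxy)-3,3a,4,5,8,9,10,10a-octahydro-1H-cyclonona[c]furan-1-yl]methanol | C=C1C/C=C\[C@@](C)(O[Si](CC)(CC)CC)CC[C@H]2[C@H]1CO[C@@]2(CO)CO[Si](c3ccccc3)(c3ccccc3)C(C)(C)C | intermediate
22 | (1R,3aR,6Z,8S,10aS)-1-[(tert-butyldiphenylsilyloxy)methyl]-8-methyl-4-methylidene-8-(triethylsilyloxy)-3,3a,4,5,8,9,10,10a-octahydro-1H-cyclonona[c]furan-1-carbaldehyde | C=C1C/C=C\[C@@](C)(O[Si](CC)(CC)CC)CC[C@H]2[C@H]1CO[C@@]2(C=O)CO[Si](c3ccccc3)(c3ccccc3)C(C)(C)C | intermediate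
23 | diethyl (3-methylbut-2-en-1-yl)phosphonate | CCOP(=O)(CC=C(C)C)OCC | starting material
24 | tert-butyl{[(1R,3aR,6Z,8S,10aS)-8-methyl-4-methylidene-1-[(1E)-4-methylpenta-1,3-dien-1-yl]-8-(triethylsilyloxy)-3,3a,4,5,8,9,10,10a-octahydro-1H-cyclonona[c]furan-1-yl]methoxy}diphenylsilane | C=C1C/C=C\[C@@](C)(O[Si](CC)(CC)CC)CC[C@H]2[C@H]1CO[C@@]2(/C=C/C=C(C)C)CO[Si](c3ccccc3)(c3ccccc3)C(C)(C)C | intermediate
25 | (1R,3aR,6Z,8S,10aS)-1-(hydroxymethyl)-8-methyl-4-methylidene-1-[(1E)-4-methylpenta-1,3-dien-1-yl]-3,3a,4,5,8,9,10,10a-octahydro-1H-cyclonona[c]furan-8-ol | C=C1C/C=C\[C@@](C)(O)CC[C@H]2[C@H]1CO[C@@]2(/C=C/C=C(C)C)CO | intermediate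
26 | 5-bromopentanoyl chloride | O=C(Cl)CCCCBr | starting material
27 | [(1R,3aR,6Z,8S,10aS)-8-hydroxy-8-methyl-4-methylidene-1-[(1E)-4-methylpenta-1,3-dien-1-yl]-3,3a,4,5,8,9,10,10a-octahydro-1H-cyclonona[c]furan-1-yl]methyl 5-bromopentanoate | C=C1C/C=C\[C@@](C)(O)CC[C@H]2[C@H]1CO[C@@]2(/C=C/C=C(C)C)COC(=O)CCCCBr | intermediate
28 | tetradecylmagnesium chloride | CCCCCCCCCCCCCC[Mg]Cl | starting material
29 | chloromagnesium 8-alkoxide of 27 | C=C1C/C=C\[C@@](C)(O[Mg]Cl)CC[C@H]2[C@H]1CO[C@@]2(/C=C/C=C(C)C)COC(=O)CCCCBr | intermediate (not isolated)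
30 | [(1R,3aR,6Z,8S,10aS)-8-hydroxy-8-methyl-4-methylidene-1-[(1E)-4-methylpenta-1,3-dien-1-yl]-3,3a,4,5,8,9,10,10a-octahydro-1H-cyclonona[c]furan-1-yl]methyl nonadecanoate (CNP0120482.1) | C=C1C/C=C\[C@@](C)(O)CC[C@H]2[C@H]1CO[C@@]2(/C=C/C=C(C)C)COC(=O)CCCCCCCCCCCCCCCCCC | target

**Total step count:** 18. **Longest linear sequence:** 18 steps (1 → 30); all coupling partners are purchased.

**Steps most likely to fail**

Step 9 (oxonium-ene cyclisation). The Lewis acid may ionise the tertiary allylic silyl ether or the PMB ether, and the cation formed after C–C bonding may lose a proton from the wrong position or undergo 2-oxonia-Cope scrambling. Fallback, setting out from 13: a hydroxyl-directed Snider carbonyl-ene reaction of the isobutenyl group with formaldehyde (paraformaldehyde, Me2AlCl, CH2Cl2, −78 → 0 °C) would give (2S,3S,6S)-1-(tert-butyldiphenylsilyloxy)-3-[(2R)-1-hydroxy-3-methylbut-3-en-2-yl]-2-[(4-methoxybenzyloxy)methyl]-6-methyl-6-(triethylsilyloxy)oct-7-en-2-ol F1. Selective tosylation of its primary hydroxyl (TsCl, pyridine) would give the primary monotosylate of that diol F2, and KOt-Bu in THF would close the oxolane by 5-exo-tet Williamson etherification, coming back to the route at 16.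

Step 12 (ring-closing metathesis). Slow closure onto the hindered vinyl group may let catalyst loading at that group and closure onto the 1,1-disubstituted olefin (seven-membered ring), or oligomerisation, compete. Fallback, setting out from 19: selective epoxidation of the 1,1-disubstituted olefin (m-CPBA, NaHCO3, CH2Cl2, −20 °C) would mask it as the 4-[2-(prop-2-enyl)oxiran-2-yl] analogue of 19 F3 (epimers at the oxirane carbon). Ring-closing metathesis of the two remaining terminal olefins (Grubbs II, toluene, 80 °C) would give the 4-spiro-oxirane analogue of 20 F4. Stereospecific deoxygenation (LiPPh2, THF; then MeI) would restore the exocyclic methylene, coming back to the route at 20.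

Step 7 (epoxide opening). Sluggish SN2 attack at a carbon flanked by the fully substituted epoxide carbon may let Lewis-acid-induced rearrangement of the epoxide or halohydrin formation by magnesium halide compete. Fallback, setting out from 10 (free epoxy alcohol): dimethyl(2-methylprop-1-enyl)aluminium F5, made from 12 and Me2AlCl, would bind the primary hydroxyl and deliver the alkenyl group intramolecularly to C3 with inversion. This would give (2R,3S,6S)-2-[(4-methoxybenzyloxy)methyl]-6-methyl-3-(2-methylprop-1-enyl)-6-(triethylsilyloxy)oct-7-ene-1,2-diol F6, whose primary hydroxyl would be silylated selectively (TBDPSCl, imidazole), coming back to the route at 13.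

**Further compounds**

F1 | step 9 | (2S,3S,6S)-1-(tert-butyldiphenylsilyloxy)-3-[(2R)-1-hydroxy-3-methylbut-3-en-2-yl]-2-[(4-methoxybenzyloxy)methyl]-6-methyl-6-(triethylsilyloxy)oct-7-en-2-ol | CC(C)(C)[Si](c1ccccc1)(c1ccccc1)OC[C@@](O)(COCc2ccc(OC)cc2)[C@H]([C@@H](CO)C(C)=C)CC[C@](C)(O[Si](CC)(CC)CC)C=C
F2 | step 9 | primary 4-methylbenzenesulfonate of F1 | CC(C)(C)[Si](c1ccccc1)(c1ccccc1)OC[C@@](O)(COCc2ccc(OC)cc2)[C@H]([C@@H](COS(=O)(=O)c2ccc(C)cc2)C(C)=C)CC[C@](C)(O[Si](CC)(CC)CC)C=C
F3 | step 12 | (2S,3S,4S)-2-[(tert-butyldiphenylsilyloxy)methyl]-2-[(4-methoxybenzyloxy)methyl]-3-[(3S)-3-methyl-3-(triethylsilyloxy)pent-4-enyl]-4-[2-(prop-2-enyl)oxiran-2-yl]oxolane | CC(C)(C)[Si](c1ccccc1)(c1ccccc1)OC[C@]1(COCc2ccc(OC)cc2)OC[C@@H](C2(CC=C)CO2)[C@@H]1CC[C@](C)(O[Si](CC)(CC)CC)C=C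
F4 | step 12 | 4-spiro-oxirane analogue of 20 (oxirane in place of the 4-methylidene group) | C1OC12C/C=C\[C@@](C)(O[Si](CC)(CC)CC)CC[C@H]3[C@H]2CO[C@@]3(COCc4ccc(OC)cc4)CO[Si](c4ccccc4)(c4ccccc4)C(C)(C)C
F5 | step 7 | dimethyl(2-methylprop-1-enyl)aluminium | CC(C)=C[Al](C)C
F6 | step 7 | (2R,3S,6S)-2-[(4-methoxybenzyloxy)methyl]-6-methyl-3-(2-methylprop-1-enyl)-6-(triethylsilyloxy)oct-7-ene-1,2-diol | OC[C@@](O)(COCc1ccc(OC)cc1)[C@H](C=C(C)C)CC[C@](C)(O[Si](CC)(CC)CC)C=C
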